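**Retrosynthetic overview**
1. Target 26 ⇐ vinyl epoxide 25 by anti hydrolysis at allylic C16. Both ring oxygens (C15–O, C16–O) come from one oxirane, installed on cis-hydrindanone 15 by a new aerobic dehydrogenative epoxidation (C–O key step).
2. 25 ⇐ tricyclic ketone 23 (CBS reduction, acetylation) ⇐ keto aldehyde 20 by Nozaki–Hiyama–Kishi closure of the eleven-membered ring at C7–C8, then Wittig methylenation at C1.
3. 20 ⇐ bicyclic enone 12 + enal 5: vinylogous Mukaiyama aldol at C11, copper hydride 1,4-reduction (C10–H), epoxidation, enol triflation at C8.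
4. 12 ⇐ 2-methylcyclopentanone + ethyl vinyl ketone (chiral-imine Michael addition, aldol condensation); 5 ⇐ methyl hydrogen (R)-3-methylglutarate.
5. Ring order: five-membered ring present from the start → six-membered ring (step 5) → eleven-membered ring (step 12).

Assumption and numbering: atoms follow the target SMILES from left to right, C1 (bears =CH2), C2=C3, C4, C5 (CH3), C6, C7 (OAc), C8=C9 (CH3 on C9), C10, C11, C12, C13, C14 (CH3), C15 (OH), C16 (OH); "α" is the face of the six-membered ring carrying the C14 methyl and C10–H, "β" the face carrying C11 and C13; the sense of induction in step 4 is taken from the analogous 2-methylcyclohexanone case.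

**Step 1**
Reactants: 1 methyl hydrogen (R)-3-methylglutarate
Product: 3 methyl (R)-5-(tert-butyldimethylsilyloxy)-3-methylpentanoate, via hydroxy ester 2 (not isolated)
Conditions: BH3·SMe2, THF, 0 °C to rt; MeOH quench, evaporate; then TBSCl, imidazole, DMF, rt
Reagents that add atoms: tert-butyldimethylsilyl chloride CC(C)(C)[Si](C)(C)Cl
Why: chemoselective borane reduction of the free acid beside the methyl ester, followed at once by silyl ether protection so that the hydroxy ester cannot lactonise; the methyl-bearing stereocentre is untouched.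

**Step 2**
Reactants: 3 methyl (R)-5-(tert-butyldimethylsilyloxy)-3-methylpentanoate
Product: 4 (R)-5-(tert-butyldimethylsilyloxy)-3-methylpentanal
Conditions: i-Bu2AlH, CH2Cl2, −78 °C; Rochelle salt work-up
Reagents that add atoms: none
Why: partial ester reduction with i-Bu2AlH stops at the aldehyde because the aluminium hemiacetal is stable at −78 °C.

**Step 3**
Reactants: 4 (R)-5-(tert-butyldimethylsilyloxy)-3-methylpentanal
Product: 5 (S,E)-7-(tert-butyldimethylsilyloxy)-5-methylhept-2-enal
Conditions: Ph3P=CHCHO, PhMe, 80 °C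
Reagents that add atoms: (triphenylphosphoranylidene)acetaldehyde O=CC=P(c1ccccc1)(c1ccccc1)c1ccccc1
Why: Wittig olefination with the stabilised formyl ylide gives the (E)-enal, which fixes the later C2=C3 geometry (the descriptor changes from R to S only through CIP priorities).

**Step 4**
Reactants: 6 2-methylcyclopentanone; 7 (S)-1-phenylethylamine; 8 ethyl vinyl ketone
Product: 11 (R)-2-methyl-2-(3-oxopentyl)cyclopentan-1-one, via ketimine 9 (not isolated), via adduct imine 10 (not isolated)
Conditions: 7, TsOH (cat.), PhMe, reflux (Dean–Stark); then 8, THF, 40 °C; then 20% aq. AcOH, rt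
Reagents that add atoms: water O
Why: chiral-imine Michael addition (deracemising alkylation through the more substituted secondary enamine): the (S)-phenylethyl group shields one enamine face so the quaternary C14 forms as R (about 90% ee expected); the minor antipode is removed as a diastereomer after step 6.

**Step 5**
Reactants: 11 (R)-2-methyl-2-(3-oxopentyl)cyclopentan-1-one
Product: 12 (R)-4,7a-dimethyl-1,2,3,6,7,7a-hexahydro-5H-inden-5-one
Conditions: NaOMe, MeOH, reflux
Reagents that add atoms: none
Why: intramolecular aldol condensation (second stage of a Robinson annulation) closes the six-membered ring as the C8 enone with the C9 methyl in place; C14 cannot epimerise.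

**Step 6**
Reactants: 12 (R)-4,7a-dimethyl-1,2,3,6,7,7a-hexahydro-5H-inden-5-one; 5 (S,E)-7-(tert-butyldimethylsilyloxy)-5-methylhept-2-enal
Product: 14 C11-alkylated bis-silyl enone, via silyl dienol ether 13 (not isolated)
Conditions: TBSOTf, Et3N, CH2Cl2, 0 °C; pentane filtration, concentrate; then 5, Tf2NH (2 mol %), CH2Cl2, −78 °C
Reagents that add atoms: tert-butyldimethylsilyl trifluoromethanesulfonate CC(C)(C)[Si](C)(C)OS(=O)(=O)C(F)(F)F
Why: vinylogous Mukaiyama aldol addition: the α-methyl-blocked dienol ether reacts at its γ-carbon C11 with the aldehyde carbon of 5, approaching anti to the pseudo-axial C14 methyl so that C11 has the target configuration; the silyl group moves to the new C1 oxygen, whose configuration does not matter.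

**Step 7**
Reactants: 14 C11-alkylated bis-silyl enone
Product: 15 cis-hydrindanone
Conditions: Cu(OAc)2·H2O (3 mol %), 1,2-bis(diphenylphosphino)benzene (3 mol %), MeSiH(OMe)2, t-BuOH, PhMe, rt
Reagents that add atoms: none
Why: ligated copper hydride conjugate reduction of the β,β-disubstituted enone; hydride adds to C10 on the α face, opposite the bulky C11 side chain, giving the cis ring fusion with C10–H, C11–H and C14–CH3 all cis, while the isolated alkene and silyl ethers are inert.

**Step 8**
Reactants: 15 cis-hydrindanone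
Product: 17 α-epoxy ketone, via enone 16 (not isolated)
Conditions: Pd(O2CCF3)2 (10 mol %), 4,5-diazafluoren-9-one (12 mol %), KHCO3 (0.5 equiv), O2 (1 atm), DMSO–H2O (20:1), 45 °C
Reagents that add atoms: dioxygen O=O
Why: Proposed new method: aerobic dehydrogenative epoxidation, in which divalent palladium forms the C16 enolate (C9 is tertiary and hindered) and loses the C15 β-hydride to give enone 16 and Pd–H, O2 converts Pd–H into Pd–OOH, and under bicarbonate buffering this hydroperoxide adds in Weitz–Scheffer fashion to C15 from the convex α face (anti to the axial C13 methylene), the enolate then closing the oxirane and returning Pd–OH, so one O2 supplies both the dehydrogenation and the oxirane oxygen and fixes C15–O on the α face; the closest known chemistry is aerobic palladium-catalysed ketone dehydrogenation to enones, alkaline hydroperoxide (Weitz–Scheffer) epoxidation, and oxygen transfer from late-metal peroxo complexes to electron-poor alkenes.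

**Step 9**
Reactants: 17 α-epoxy ketone
Product: 18 enol triflate
Conditions: KN(SiMe3)2, PhNTf2, THF, −78 to −40 °C
Reagents that add atoms: N-phenylbis(trifluoromethanesulfonimide) O=S(=O)(N(c1ccccc1)S(=O)(=O)C(F)(F)F)C(F)(F)F
Why: regioselective enol triflate formation: oxirane carbon C16 has no enolisable hydrogen, so only C9 is deprotonated and O-sulfonylation fixes the tetrasubstituted C8=C9 bond.

**Step 10**
Reactants: 18 enol triflate
Product: 19 diol
Conditions: HF·pyridine, pyridine, THF, 0 °C to rt
Reagents that add atoms: none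
Why: fluoride-mediated desilylation removes both silyl ethers; the enol triflate survives and the oxirane, next to an electron-poor alkene, resists buffered HF.

**Step 11**
Reactants: 19 diol
Product: 20 keto aldehyde
Conditions: Dess–Martin periodinane, NaHCO3, CH2Cl2, 0 °C to rt
Reagents that add atoms: none
Why: Dess–Martin oxidation turns the primary alcohol into the C7 aldehyde and the allylic C1 alcohol into the enone in one operation, removing the C1 epimer mixture.

**Step 12**
Reactants: 20 keto aldehyde
Product: 21 tricyclic hydroxy enone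
Conditions: CrCl2 (8 equiv), NiCl2 (2 mol %), DMSO–THF (3:1), 0.002 M, slow addition, rt
Reagents that add atoms: none
Why: Nozaki–Hiyama–Kishi reaction: nickel inserts into the alkenyl triflate and transmetallates to trivalent chromium, and the alkenylchromium adds to the aldehyde (not the enone) under high dilution, closing the eleven-membered ring at C7–C8; both C7 epimers are carried on.

**Step 13**
Reactants: 21 tricyclic hydroxy enone
Product: 22 tricyclic triene alcohol
Conditions: Ph3PCH3Br, KOt-Bu (3 equiv of ylide), THF, 0 °C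
Reagents that add atoms: methyltriphenylphosphonium bromide C[P+](c1ccccc1)(c1ccccc1)c1ccccc1.[Br-]
Why: Wittig methylenation of the C1 ketone completes the exocyclic-methylene diene; the free alcohol is tolerated as its alkoxide and C11 is expected to be held by the tricyclic frame.

**Step 14**
Reactants: 22 tricyclic triene alcohol
Product: 23 tricyclic ketone
Conditions: Dess–Martin periodinane, NaHCO3, CH2Cl2, 0 °C
Reagents that add atoms: none
Why: Dess–Martin oxidation of the allylic alcohol converges both C7 epimers into one enone.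

**Step 15**
Reactants: 23 tricyclic ketone
Product: 24 (7S)-alcohol
Conditions: (R)-2-methyl-CBS-oxazaborolidine (0.5 equiv), catecholborane, PhMe, −78 °C
Reagents that add atoms: none
Why: Corey–Bakshi–Shibata reduction: with the fully substituted alkenyl group as the large and C6H2 as the small substituent, the (R)-oxazaborolidine delivers hydride to give the (7S)-carbinol under reagent control.

**Step 16**
Reactants: 24 (7S)-alcohol
Product: 25 (7S)-acetate
Conditions: Ac2O, DMAP, pyridine, CH2Cl2, 0 °C
Reagents that add atoms: acetic anhydride CC(=O)OC(C)=O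
Why: DMAP-catalysed acylation of the secondary allylic alcohol with retention at C7.

**Step 17**
Reactants: 25 (7S)-acetate
Product: 26 target CNP0291538.1
Conditions: HClO4 (3 mol %), THF–H2O (3:1), 0 °C
Reagents that add atoms: water O
Why: acid-catalysed anti epoxide hydrolysis: water attacks the activated allylic C16 from the β face with inversion while neopentyl C15 keeps its α oxygen, giving the trans-diol with C15–OH cis and C16–OH trans to the C14 methyl.

**Compound list**
1 | methyl hydrogen (R)-3-methylglutarate [(R)-5-methoxy-3-methyl-5-oxopentanoic acid] | COC(=O)C[C@H](C)CC(=O)O | starting material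
2 | methyl (R)-5-hydroxy-3-methylpentanoate | COC(=O)C[C@H](C)CCO | intermediate
3 | methyl (R)-5-(tert-butyldimethylsilyloxy)-3-methylpentanoate | COC(=O)C[C@H](C)CCO[Si](C)(C)C(C)(C)C | intermediate
4 | (R)-5-(tert-butyldimethylsilyloxy)-3-methylpentanal | O=CC[C@H](C)CCO[Si](C)(C)C(C)(C)C | intermediate
5 | (S,E)-7-(tert-butyldimethylsilyloxy)-5-methylhept-2-enal (C1–C7 fragment) | O=C/C=C/C[C@H](C)CCO[Si](C)(C)C(C)(C)C | intermediate
6 | 2-methylcyclopentanone (racemic) | CC1CCCC1=O | starting material
7 | (S)-1-phenylethylamine | C[C@H](N)c1ccccc1 | starting material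
8 | ethyl vinyl ketone (pent-1-en-3-one) | CCC(=O)C=C | starting material
9 | N-[(S)-1-phenylethyl] ketimine of 6 | C[C@H](N=C1CCCC1C)c1ccccc1 | intermediate
10 | N-[(S)-1-phenylethyl] imine (ring carbonyl) of 11 | C[C@H](N=C1CCC[C@]1(C)CCC(=O)CC)c1ccccc1 | intermediate
11 | (R)-2-methyl-2-(3-oxopentyl)cyclopentan-1-one | O=C1CCC[C@]1(C)CCC(=O)CC | intermediate
12 | (R)-4,7a-dimethyl-1,2,3,6,7,7a-hexahydro-5H-inden-5-one (C8 ketone, C9=C10) | O=C1C(C)=C2CCC[C@]2(C)CC1 | intermediate
13 | tert-butyldimethylsilyl dienol ether of 12 (C8–OSi, C8=C9, C10=C11) | CC(C)(C)[Si](C)(C)OC1=C(C)C2=CCC[C@]2(C)CC1 | intermediate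
14 | enone 12 carrying at C11 (β, trans to the C14 methyl) the (2E,5S)-1,7-bis(tert-butyldimethylsilyloxy)-5-methylhept-2-en-1-yl chain; C1 epimers | CC(C)(C)[Si](C)(C)OCC[C@@H](C)C/C=C/C(O[Si](C)(C)C(C)(C)C)[C@@H]1CC[C@]2(C)CCC(=O)C(C)=C12 | intermediate
15 | cis-fused C8 ketone from 14 (C10–H, C11–H and C14–CH3 all α; C9 epimers) | CC(C)(C)[Si](C)(C)OCC[C@@H](C)C/C=C/C(O[Si](C)(C)C(C)(C)C)[C@@H]1CC[C@]2(C)CCC(=O)C(C)[C@H]12 | intermediate
16 | C15=C16 enone from 15 | CC(C)(C)[Si](C)(C)OCC[C@@H](C)C/C=C/C(O[Si](C)(C)C(C)(C)C)[C@@H]1CC[C@]2(C)C=CC(=O)C(C)[C@H]12 | intermediate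
17 | 15,16-α-epoxy C8 ketone (oxirane cis to the C14 methyl) | CC(C)(C)[Si](C)(C)OCC[C@@H](C)C/C=C/C(O[Si](C)(C)C(C)(C)C)[C@@H]1CC[C@]2(C)[C@H]3O[C@H]3C(=O)C(C)[C@H]12 | intermediate
18 | C8 enol triflate (C8=C9) of 17 | CC(C)(C)[Si](C)(C)OCC[C@@H](C)C/C=C/C(O[Si](C)(C)C(C)(C)C)[C@@H]1CC[C@]2(C)[C@H]3O[C@H]3C(OS(=O)(=O)C(F)(F)F)=C(C)[C@H]12 | intermediate
19 | C1,C7-diol of 18 (C1 epimers) | OCC[C@@H](C)C/C=C/C(O)[C@@H]1CC[C@]2(C)[C@H]3O[C@H]3C(OS(=O)(=O)C(F)(F)F)=C(C)[C@H]12 | intermediate
20 | keto aldehyde (C1 enone, C7 aldehyde, C8 triflate, α-epoxide) | O=CC[C@@H](C)C/C=C/C(=O)[C@@H]1CC[C@]2(C)[C@H]3O[C@H]3C(OS(=O)(=O)C(F)(F)F)=C(C)[C@H]12 | intermediate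
21 | tricyclic hydroxy enone (C1 ketone, C7 carbinol as both epimers, α-epoxide) | O=C1/C=C/C[C@H](C)CC(O)C2=C(C)[C@@H]3[C@H]1CC[C@]3(C)[C@H]4O[C@H]42 | intermediate
22 | tricyclic triene alcohol (C1 methylene, C7 carbinol epimers, α-epoxide) | C=C1/C=C/C[C@H](C)CC(O)C2=C(C)[C@@H]3[C@H]1CC[C@]3(C)[C@H]4O[C@H]42 | intermediate
23 | tricyclic C7 ketone (C1 methylene, α-epoxide) | C=C1/C=C/C[C@H](C)CC(=O)C2=C(C)[C@@H]3[C@H]1CC[C@]3(C)[C@H]4O[C@H]42 | intermediate
24 | (7S)-alcohol (α-epoxide) | C=C1/C=C/C[C@H](C)C[C@H](O)C2=C(C)[C@@H]3[C@H]1CC[C@]3(C)[C@H]4O[C@H]42 | intermediate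
25 | (7S)-acetate (α-epoxide) | C=C1/C=C/C[C@H](C)C[C@H](OC(C)=O)C2=C(C)[C@@H]3[C@H]1CC[C@]3(C)[C@H]4O[C@H]42 | intermediate
26 | CNP0291538.1: (5S,7S,10S,11R,14S,15R,16R) 7-acetate 15α,16β-diol | C=C1/C=C/C[C@H](C)C[C@H](OC(C)=O)C2=C(C)[C@@H]3[C@H]1CC[C@]3(C)[C@@H](O)[C@@H]2O | target

**Step count**
Total: 17 steps. Longest linear sequence: 15 steps (steps 1–3, then 6–17).

**Three steps most likely to fail**

Step 8 (proposed new aerobic dehydrogenative epoxidation). The hydroperoxide may not be transferred to the enone, or dehydrogenation may stall. The fallback uses known chemistry and sets out from 15. LiN(i-Pr)2 then Me3SiCl (THF, −78 °C) gives the kinetic trimethylsilyl enol ether F1 on the C16 side. Saegusa–Ito dehydrogenation with Pd(OAc)2 in MeCN gives enone 16, now isolated. Weitz–Scheffer epoxidation (t-BuOOH, DBU, CH2Cl2, 0 °C) from the convex α face then returns to the route at 17.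

Step 12 (eleven-membered ring closure at a hindered tetrasubstituted alkenyl triflate, with an enone in the chain). The fallback sets out from diol 19 and closes the ring before the C1 ketone exists, changing which intermediate is cyclised and the order of the redox steps. TEMPO/PhI(OAc)2 oxidises only the primary alcohol to hydroxy aldehyde F2. The chromium/nickel coupling on this more flexible, enone-free substrate gives tricyclic diol F3. Dess–Martin oxidation gives tricyclic dione F4. One equivalent of Ph3P=CH2 at −78 °C methylenates the C1 ketone (selectivity over the C7 carbonyl, which sits next to the fully substituted C8=C9 unit, is assumed) and returns to the route at 23.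

Step 17 (final hydrolysis). Risks are 1,4-opening, participation of the C7 acetate and acid sensitivity of the diene. The fallback sets out from alcohol 24 and opens the oxirane before acetylation with a carbonyl oxygen nucleophile instead of water. Acetone with BF3·OEt2 (cat., −30 °C) attacks allylic C16 with inversion and closes to the trans-fused acetonide alcohol F5. Ac2O/DMAP gives acetonide acetate F6. 80% aqueous AcOH at rt removes the acetonide and returns to the route at 26.

**Further compounds**
F1 | step 8 | trimethylsilyl enol ether of 15 (C8–OSiMe3, C8=C16) | CC(C)(C)[Si](C)(C)OCC[C@@H](C)C/C=C/C(O[Si](C)(C)C(C)(C)C)[C@@H]1CC[C@]2(C)CC=C(O[Si](C)(C)C)C(C)[C@H]12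
F2 | step 12 | hydroxy aldehyde (C7 aldehyde, C1 carbinol, C8 triflate, α-epoxide) | O=CC[C@@H](C)C/C=C/C(O)[C@@H]1CC[C@]2(C)[C@H]3O[C@H]3C(OS(=O)(=O)C(F)(F)F)=C(C)[C@H]12
F3 | step 12 | tricyclic diol (C1 and C7 carbinols, α-epoxide) | OC1/C=C/C[C@H](C)CC(O)C2=C(C)[C@@H]3[C@H]1CC[C@]3(C)[C@H]4O[C@H]42
F4 | step 12 | tricyclic dione (C1 and C7 ketones, α-epoxide) | O=C1/C=C/C[C@H](C)CC(=O)C2=C(C)[C@@H]3[C@H]1CC[C@]3(C)[C@H]4O[C@H]42
F5 | step 17 | trans-15,16-acetonide of the (7S)-alcohol | C=C1/C=C/C[C@H](C)C[C@H](O)C2=C(C)[C@@H]3[C@H]1CC[C@]3(C)[C@@H](OC(C)(C)O4)[C@@H]24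
F6 | step 17 | trans-15,16-acetonide of the (7S)-acetate | C=C1/C=C/C[C@H](C)C[C@H](OC(C)=O)C2=C(C)[C@@H]3[C@H]1CC[C@]3(C)[C@@H](OC(C)(C)O4)[C@@H]24
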